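All runs are calculated with made-up constants; noise was put on by code.

Too much left-handed substrate is left over. In the eta run at 4.00 h, left-handed substrate and left-handed product add up to 52.0%, yet they can account for half of the charge.

| flask | left-handed substrate | right-handed substrate | reagent | free catalyst | racemization catalyst | remark | time |
|---|---|---|---|---|---|---|---|
| eta | 0.13 M | 0.13 M | 0.17 M | 6.5 mM | 25 mM | run made earlier |  |
| alpha | 0.13 M | 0.13 M | 0.39 M | 6.5 mM | 25 mM | run made earlier |  |
| theta | 0.13 M | 0.13 M | 0.26 M | 6.5 mM | 50 mM | run made earlier |  |
| flask | 0.13 M | 0.13 M | 0.260 M | 6.5 mM | 25 mM |  | 6.0 h |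

| run | time / h | left-handed product / % | right-handed product / % | left-handed substrate / % |
|---|---|---|---|---|
| eta | 0.500 | 5.8 | 2.6 | 44.8 |
| eta | 1.00 | 9.7 | 5.0 | 41.7 |
| eta | 1.50 | 11.9 | 6.5 | 39.4 |
| eta | 2.00 | 13.1 | 7.8 | 37.7 |
| eta | 2.50 | 14.6 | 8.7 | 37.0 |
| eta | 3.00 | 16.2 | 9.2 | 35.5 |
| eta | 4.00 | 17.6 | 10.6 | 34.4 |
| alpha | 0.500 | 11.2 | 6.6 | 38.8 |
| alpha | 1.00 | 18.3 | 11.6 | 33.6 |
| alpha | 1.50 | 22.6 | 13.6 | 29.1 |
| alpha | 2.00 | 26.4 | 15.6 | 26.1 |
| alpha | 2.50 | 27.5 | 18.1 | 23.6 |
| alpha | 3.00 | 30.5 | 18.5 | 22.5 |
| alpha | 4.00 | 33.1 | 21.9 | 20.7 |
| theta | 0.250 | 4.5 | 1.9 | 45.4 |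
| theta | 0.500 | 8.3 | 4.7 | 42.4 |
| theta | 1.00 | 13.1 | 8.0 | 38.7 |
| theta | 2.00 | 19.4 | 10.4 | 33.1 |
| theta | 4.00 | 24.4 | 16.1 | 29.8 |

(readings scatter by 0.5 percentage points)

- free catalyst is single-handed; left-handed substrate and right-handed substrate are mirror images of each other, charged as a racemate, each of them at the stated concentration
- the numbers in the tables scatter by 0.5 percentage points (one standard deviation)
- an excess is below zero if the other one leads

1. left-handed product and right-handed product together, in percent of the left-handed substrate and right-handed substrate charged together, at 6.0 h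
2. excess of left-handed product over right-handed product in the product at 6.0 h
3. whether the exchange between left-handed substrate and right-handed substrate keeps pace with the reaction: how far the product's excess at 6.0 h gets from its value without exchange to its value with instant exchange (above 80% keeps pace, below 20% hardly takes part, else lags behind)

*Where does the extra 2 percentage points come from?* From right-handed substrate. The racemization catalyst turns it into left-handed substrate, which the free catalyst consumes faster: the eta run holds more left-handed than right-handed product.

*How fast is this exchange at the flask's 25 mM?* Let the transfer per hour be k_x times the gap between the two substrates. The alpha run transferred 3.8 points. The final gaps were 3 points in eta and 3.6 points in alpha. Taking those as typical, my reading is k_x = 0.220 h⁻¹. Each transfer changes the gap from both sides, so the gap closes in τ_x = 2.28 h.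

*And the reaction?* The theta run has the flask's reagent charge. Its product at 0.500 h gives a first-order slope at the start, k_r = 0.279 h⁻¹, so the substrate's time at the start is τ_r = 3.59 h. That is a start value and no constant: averaged up to 4.00 h, the same reckoning on the theta run gives 0.130 h⁻¹.

*Your quantity?* The exchange number, N = τ_r/τ_x = 1.58: exchange times per substrate time at the start.

*Above one, so it keeps pace?* No. By 1.00 h the theta run had made about half of its product at 4.00 h, and that is sooner than τ_x. I commit to lagging behind.

The forecast says 46%, 23.5% and lags behind: “roughly halfway, so exchange lags behind”.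

The flask gives 45.8%, an excess of 24.1%, and lags behind, at 47% of the way.

    reagent + free catalyst + left-handed substrate → free catalyst + left-handed product (k = 242 M⁻² h⁻¹)
    reagent + free catalyst + right-handed substrate → free catalyst + right-handed product (k = 136 M⁻² h⁻¹)
    left-handed substrate + racemization catalyst ⇌ right-handed substrate + racemization catalyst, rate k3*[racemization catalyst]*[left-handed substrate] forward; the back reaction follows from the equilibrium constant (k = 11.5 M⁻¹ h⁻¹)
    2 free catalyst → spent catalyst A (k = 38.8 M⁻¹ h⁻¹)
    reagent + racemization catalyst → spent catalyst B (k = 0.473 M⁻¹ h⁻¹)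

With N at 1.58, the flask still holds unequal substrates at 6.0 h: 52% of the left-handed charge remains against 57% of the right-handed. A neighbouring flask has 0.026 M of free catalyst instead of 6.5 mM. With the start rate proportional to free catalyst, as in the equations above, τ_r falls to 0.898 h and N to 0.395, and this τ_r is shorter than τ_x. It reaches 60.9% of product, and its excess is lower than the flask's, at 21.6%.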